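Numbering (tetralin): C1 iPr, C4 Me, C5 and C6 OH, C7 CHO, C8 joined to C3' of pyranone ring C. Ring A is the saturated ring and ring B the arene.
Cuts: the four O–benzyl bonds come last, then C8–C8a and C4a–C5 of ring B. This works because C5–C8 carry O, O, CHO and ring C in unbroken sequence between C4a and C8a of a p-menthane ring, which is the pattern C3–C6 of a 2-pyranone plus the C=C of a carvomenthone enamine.
The diene pyranone is cut at O1–C2 and C4–C5 into a ring C β-keto thioester (the thioester is the latent CHO) and benzyloxymalonyl dichloride. Ring C is cut at its styryl C=C and at C3'–C(acyl).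
Forward order: ring C (bought as triacetic acid lactone) gains the styryl arm and the C3' acyl chain. The diene pyranone is then annulated onto it, ring A (from carvone) becomes the enamine, ring B closes between the two, and debenzylation ends the route.
Stereochemistry: C1 comes from (S)-carvone. C4 comes from equilibration to trans-carvomenthone and is then guarded by kinetic enol triflate formation and an acid-free amination. The E alkene comes from aldol dehydration.

Key step: step 13

Assumption: the hindered C8–C3' axis carries no assigned configuration in the target, so rotamers about it are treated as one compound.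
Shorthand: "ring C unit" = 4-(benzyloxy)-6-{(E)-2-[4-(benzyloxy)phenyl]ethenyl}-2-oxo-2H-pyran-3-yl.

Step 1
Reactants: 1 4-hydroxy-6-methyl-2H-pyran-2-one (triacetic acid lactone)
Product: 2 4-(benzyloxy)-6-methyl-2H-pyran-2-one
Conditions: BnBr, K2CO3, DMF, 50 °C
Reagents that add atoms: benzyl bromide, BrCc1ccccc1
Why: Williamson-type O-alkylation of the vinylogous carboxylic acid at O4 is the usual way to mask this lactone, and the benzyl group falls in the final BCl3 step.

Step 2
Reactants: 2 4-(benzyloxy)-6-methyl-2H-pyran-2-one; 3 4-(benzyloxy)benzaldehyde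
Product: 6 4-(benzyloxy)-6-{(E)-2-[4-(benzyloxy)phenyl]ethenyl}-2H-pyran-2-one, via 6-lithiomethyl pyranone 4 (not isolated), via aldol adduct 5 (not isolated)
Conditions: LiN(SiMe3)2, THF, −78 °C; 3; H2O; crude 5, TsOH·H2O (cat.), toluene, 60 °C
Reagents that add atoms: none
Why: Vinylogous aldol addition of the 6-methyl dienolate is followed by acid-catalysed dehydration of the 4-alkoxybenzylic alcohol, and conjugation with both π systems should make the E alkene the product.

Step 3
Reactants: 6 4-(benzyloxy)-6-{(E)-2-[4-(benzyloxy)phenyl]ethenyl}-2H-pyran-2-one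
Product: 8 ring C unit carboxylic acid (CO2H on C3'), via 3-lithiopyranone 7 (not isolated)
Conditions: LiN(iPr)2, THF, −78 °C; CO2 (g); 1 M HCl
Reagents that add atoms: carbon dioxide, O=C=O
Why: Directed lithiation of a 4-alkoxy-2-pyranone at C3, the position flanked by the lactone carbonyl and the alkoxy group (no acidic 6-alkyl group remains), is followed by carboxylation of the vinyl-lithium species.

Step 4
Reactants: 8 ring C unit carboxylic acid; 9 2,2-dimethyl-1,3-dioxane-4,6-dione (Meldrum's acid)
Product: 11 S-ethyl 3-(ring C unit)-3-oxopropanethioate, via acyl Meldrum's acid 10 (not isolated)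
Conditions: DCC, DMAP, CH2Cl2, 0 → 23 °C; filter, wash; EtSH, toluene, 80 °C (sealed)
Reagents that add atoms: ethanethiol, CCS
Why: Carbodiimide-mediated C-acylation of Meldrum's acid, then thermolysis to an acylketene trapped by the thiol, is the standard acyl Meldrum's acid route to β-keto thioesters, and it avoids the strong bases and Lewis acids that a 3-acyl-4-benzyloxypyranone would not tolerate.

Step 5
Reactants: 12 2-(benzyloxy)acetic acid
Product: 14 2-(benzyloxy)propanedioic acid, via dilithium enediolate 13 (not isolated)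
Conditions: LiN(iPr)2 (2.2 equiv), THF, −78 → −20 °C; CO2 (g), −78 °C; 1 M HCl, 0 °C
Reagents that add atoms: carbon dioxide, O=C=O
Why: Double deprotonation gives the enediolate of the glycolic acid ether, and its carboxylation is the classical malonic acid synthesis from carboxylic acid dianions.

Step 6
Reactants: 14 2-(benzyloxy)propanedioic acid
Product: 15 2-(benzyloxy)propanedioyl dichloride
Conditions: (COCl)2, DMF (cat.), CH2Cl2, 0 → 23 °C; evaporate, use directly
Reagents that add atoms: oxalyl chloride, O=C(Cl)C(=O)Cl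
Why: Acid chloride formation with oxalyl chloride under catalytic DMF (Vilsmeier-type activation) runs near room temperature, below the decarboxylation range of the malonic acid.

Step 7
Reactants: 11 S-ethyl 3-(ring C unit)-3-oxopropanethioate; 15 2-(benzyloxy)propanedioyl dichloride
Product: 16 S-ethyl 3-(benzyloxy)-4-hydroxy-2-oxo-6-(ring C unit)-2H-pyran-5-carbothioate
Conditions: toluene, 4 Å MS, argon purge, 60 °C
Reagents that add atoms: none
Why: This is the known cyclocondensation of a 1,3-dicarbonyl compound with a malonyl dichloride (through its chlorocarbonylketene), in which C-acylation at the activated methylene forms C4–C5 and acylation of the ketone enol oxygen forms O1–C2, and because the second carbonyl of 11 is a thioester only the ring C ketone can supply O1, which places ring C at C6 and the thioester at C5.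

Step 8
Reactants: 16 S-ethyl 3-(benzyloxy)-4-hydroxy-2-oxo-6-(ring C unit)-2H-pyran-5-carbothioate
Product: 17 S-ethyl 3,4-bis(benzyloxy)-2-oxo-6-(ring C unit)-2H-pyran-5-carbothioate
Conditions: BnBr, K2CO3, DMF, 23 °C
Reagents that add atoms: benzyl bromide, BrCc1ccccc1
Why: Williamson-type O-alkylation of the acidic 4-hydroxy-2-pyranone under carbonate conditions gives the 4-alkoxy-2-pyranone, and the thioester and the other benzyl ethers are inert to K2CO3 at room temperature.

Step 9
Reactants: 17 S-ethyl 3,4-bis(benzyloxy)-2-oxo-6-(ring C unit)-2H-pyran-5-carbothioate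
Product: 18 3,4-bis(benzyloxy)-2-oxo-6-(ring C unit)-2H-pyran-5-carbaldehyde
Conditions: Et3SiH, Pd/C (10 % Pd), acetone–CH2Cl2, 23 °C
Reagents that add atoms: none
Why: In the Fukuyama reduction zerovalent palladium inserts into the acyl C–S bond and the silane delivers hydride, a neutral method that stops at the aldehyde and in aprotic solvent should leave lactones, benzyl ethers and the disubstituted styryl alkene alone.

Step 10
Reactants: 19 (S)-(+)-carvone
Product: 21 (2S,5S)-2-methyl-5-(propan-2-yl)cyclohexan-1-one (trans-carvomenthone), via carvomenthone epimer mixture 20 (not isolated)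
Conditions: H2 (1 atm), Pd/C, MeOH, 23 °C; filter; NaOMe (cat.), MeOH, 23 °C; chromatography
Reagents that add atoms: none
Why: Heterogeneous catalytic hydrogenation saturates both C=C bonds, and enolate equilibration then places the C2 methyl group equatorial and trans to the equatorial isopropyl group at the carvone-derived C5, which sets the (2S) centre (future C4) under thermodynamic control.

Step 11
Reactants: 21 trans-carvomenthone
Product: 23 (3R,6S)-6-methyl-3-(propan-2-yl)cyclohex-1-en-1-yl trifluoromethanesulfonate, via kinetic lithium enolate 22 (not isolated)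
Conditions: LiN(iPr)2, THF, −78 °C; PhNTf2, −78 → 0 °C; H2O
Reagents that add atoms: N-phenylbis(trifluoromethanesulfonimide), O=S(=O)(N(c1ccccc1)S(=O)(=O)C(F)(F)F)C(F)(F)F
Why: Kinetic deprotonation by the hindered amide base at the methylene α-carbon, followed by O-sulfonylation (enol triflate formation), fixes the double bond between the future C4a and C8a without touching the C–H at the methyl-bearing carbon, so that centre keeps its configuration.

Step 12
Reactants: 23 (3R,6S)-6-methyl-3-(propan-2-yl)cyclohex-1-en-1-yl trifluoromethanesulfonate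
Product: 24 1-[(3R,6S)-6-methyl-3-(propan-2-yl)cyclohex-1-en-1-yl]pyrrolidine
Conditions: pyrrolidine, Pd2(dba)3 (cat.), BINAP (cat.), Cs2CO3, toluene, 80 °C; filter under argon, bulb-to-bulb distillation, use at once
Reagents that add atoms: pyrrolidine, C1CCNC1
Why: Buchwald–Hartwig-type amination of an alkenyl triflate (insertion of zerovalent palladium into the C–O bond, amine binding, deprotonation, reductive elimination) puts nitrogen exactly where the triflate was, and with only carbonate base present the enamine cannot equilibrate through its iminium ion toward the cis isomer favoured by allylic strain, so the double bond stays at C4a=C8a and C4 stays S.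

Step 13
Reactants: 18 3,4-bis(benzyloxy)-2-oxo-6-(ring C unit)-2H-pyran-5-carbaldehyde; 24 1-[(3R,6S)-6-methyl-3-(propan-2-yl)cyclohex-1-en-1-yl]pyrrolidine
Product: 27 tetra-O-benzyl heimiomycin A, (1R,4S)-5,6-bis(benzyloxy)-4-methyl-1-(propan-2-yl)-8-(ring C unit)-1,2,3,4-tetrahydronaphthalene-7-carbaldehyde, via bridged lactone 25 (not isolated), via aminocyclohexadiene 26 (not isolated)
Conditions: 24 (1.5 equiv), toluene, 4 Å MS, 23 → 90 °C; then SiO2 slurry, 23 °C
Reagents that add atoms: none
Why: The electron-rich enamine carbon C8a bonds to pyranone C6, the β-carbon of the C5 enal and the δ-carbon of the lactone dienoate, and the dienolate so formed closes from C3 onto the iminium carbon C4a, a strongly asynchronous inverse-electron-demand Diels–Alder reaction that gives bridged lactone 25. Cycloreversion of 25 expels CO2 to aminocyclohexadiene 26, and mild acid ionises the C4a–N bond to an alkoxy-stabilised arenium ion that loses the C8a proton, so pyrrolidine leaves and ring B becomes aromatic. The closest known reaction type is the cycloaddition of 2-pyranones bearing a C5 acceptor (coumalate type) with enamines of cyclic ketones, which gives benzo-fused carbocycles in this same orientation after loss of CO2 and amine. Ring B closes as a six-membered carbocycle by intermolecular (4+2) annulation onto the C4a=C8a bond of ring A, forming C8–C8a and C4a–C5 in one operation. No lasting stereocentre is created, since the four sp3 centres of 25 are erased on aromatisation and facial selectivity is therefore irrelevant, while C1 and C4 are spectators and C4 is safe because no proton source is present until the enamine has been consumed. The step needs site selectivity for the formyl-bearing pyranone over ring C and for C6 over C4 and the formyl carbon: ring C is deactivated by its 4'-benzyloxy donor and twisted out of conjugation, both carbonyl groups of the diene ring polarise C6, C4 is damped by its own benzyloxy donor, and addition to the formyl group is reversible whereas CO2 loss is not.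

Step 14
Reactants: 27 tetra-O-benzyl heimiomycin A
Product: 28 heimiomycin A
Conditions: BCl3, pentamethylbenzene, CH2Cl2, −78 → −40 °C; MeOH–CHCl3 quench, H2O
Reagents that add atoms: none
Why: Lewis-acid debenzylation with BCl3, with pentamethylbenzene as a non-basic benzyl cation scavenger (Friedel–Crafts capture), cleaves aryl and vinylogous-ester benzyl ethers at low temperature without touching the styryl alkene, the aldehyde or the lactone, whereas hydrogenolysis would saturate the alkene.

Compound list
1 | 4-hydroxy-6-methyl-2H-pyran-2-one (triacetic acid lactone) | Cc1cc(O)cc(=O)o1 | starting material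
2 | 4-(benzyloxy)-6-methyl-2H-pyran-2-one | Cc1cc(OCc2ccccc2)cc(=O)o1 | intermediate
3 | 4-(benzyloxy)benzaldehyde | O=Cc1ccc(OCc2ccccc2)cc1 | starting material
4 | 4-(benzyloxy)-6-(lithiomethyl)-2H-pyran-2-one | [Li]Cc1cc(OCc2ccccc2)cc(=O)o1 | intermediate
5 | 4-(benzyloxy)-6-{2-[4-(benzyloxy)phenyl]-2-hydroxyethyl}-2H-pyran-2-one (racemic) | OC(Cc1cc(OCc2ccccc2)cc(=O)o1)c1ccc(OCc2ccccc2)cc1 | intermediate
6 | 4-(benzyloxy)-6-{(E)-2-[4-(benzyloxy)phenyl]ethenyl}-2H-pyran-2-one | O=c1cc(OCc2ccccc2)cc(/C=C/c2ccc(OCc3ccccc3)cc2)o1 | intermediate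
7 | 4-(benzyloxy)-6-{(E)-2-[4-(benzyloxy)phenyl]ethenyl}-3-lithio-2H-pyran-2-one | [Li]c1c(OCc2ccccc2)cc(/C=C/c2ccc(OCc3ccccc3)cc2)oc1=O | intermediate
8 | 4-(benzyloxy)-6-{(E)-2-[4-(benzyloxy)phenyl]ethenyl}-2-oxo-2H-pyran-3-carboxylic acid | OC(=O)c1c(OCc2ccccc2)cc(/C=C/c2ccc(OCc3ccccc3)cc2)oc1=O | intermediate
9 | 2,2-dimethyl-1,3-dioxane-4,6-dione (Meldrum's acid) | CC1(C)OC(=O)CC(=O)O1 | starting material
10 | 5-[hydroxy(ring C unit)methylidene]-2,2-dimethyl-1,3-dioxane-4,6-dione | CC1(C)OC(=O)C(=C(O)c2c(OCc3ccccc3)cc(/C=C/c3ccc(OCc4ccccc4)cc3)oc2=O)C(=O)O1 | intermediate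
11 | S-ethyl 3-(4-(benzyloxy)-6-{(E)-2-[4-(benzyloxy)phenyl]ethenyl}-2-oxo-2H-pyran-3-yl)-3-oxopropanethioate | CCSC(=O)CC(=O)c1c(OCc2ccccc2)cc(/C=C/c2ccc(OCc3ccccc3)cc2)oc1=O | intermediate
12 | 2-(benzyloxy)acetic acid | OC(=O)COCc1ccccc1 | starting material
13 | dilithium enediolate of 2-(benzyloxy)acetic acid | [Li]OC(O[Li])=COCc1ccccc1 | intermediate
14 | 2-(benzyloxy)propanedioic acid | OC(=O)C(OCc1ccccc1)C(=O)O | intermediate
15 | 2-(benzyloxy)propanedioyl dichloride | O=C(Cl)C(OCc1ccccc1)C(=O)Cl | intermediate
16 | S-ethyl 3-(benzyloxy)-4-hydroxy-2-oxo-6-(ring C unit)-2H-pyran-5-carbothioate | CCSC(=O)c1c(O)c(OCc2ccccc2)c(=O)oc1-c1c(OCc2ccccc2)cc(/C=C/c2ccc(OCc3ccccc3)cc2)oc1=O | intermediate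
17 | S-ethyl 3,4-bis(benzyloxy)-2-oxo-6-(ring C unit)-2H-pyran-5-carbothioate | CCSC(=O)c1c(OCc2ccccc2)c(OCc2ccccc2)c(=O)oc1-c1c(OCc2ccccc2)cc(/C=C/c2ccc(OCc3ccccc3)cc2)oc1=O | intermediate
18 | 3,4-bis(benzyloxy)-6-(4-(benzyloxy)-6-{(E)-2-[4-(benzyloxy)phenyl]ethenyl}-2-oxo-2H-pyran-3-yl)-2-oxo-2H-pyran-5-carbaldehyde | O=Cc1c(OCc2ccccc2)c(OCc2ccccc2)c(=O)oc1-c1c(OCc2ccccc2)cc(/C=C/c2ccc(OCc3ccccc3)cc2)oc1=O | intermediate
19 | (S)-(+)-carvone | CC(=C)[C@H]1CC=C(C)C(=O)C1 | starting material
20 | (5S)-2-methyl-5-(propan-2-yl)cyclohexan-1-one, mixture of C2 epimers | CC(C)[C@H]1CCC(C)C(=O)C1 | intermediate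
21 | (2S,5S)-2-methyl-5-(propan-2-yl)cyclohexan-1-one (trans-carvomenthone) | CC(C)[C@H]1CC[C@H](C)C(=O)C1 | intermediate
22 | lithium (3R,6S)-6-methyl-3-(propan-2-yl)cyclohex-1-en-1-olate | CC(C)[C@H]1CC[C@H](C)C(O[Li])=C1 | intermediate
23 | (3R,6S)-6-methyl-3-(propan-2-yl)cyclohex-1-en-1-yl trifluoromethanesulfonate | CC(C)[C@H]1CC[C@H](C)C(OS(=O)(=O)C(F)(F)F)=C1 | intermediate
24 | 1-[(3R,6S)-6-methyl-3-(propan-2-yl)cyclohex-1-en-1-yl]pyrrolidine | CC(C)[C@H]1CC[C@H](C)C(N2CCCC2)=C1 | intermediate
25 | bridged cycloadduct, a 2-oxabicyclo[2.2.2]oct-5-en-3-one spanning pyranone C3/C6 and C4a/C8a (pyrrolidine on C4a; C1 R, C4 S; the four new centres transient) | O=C1OC2(c3c(OCc4ccccc4)cc(/C=C/c4ccc(OCc5ccccc5)cc4)oc3=O)C(C=O)=C(OCc3ccccc3)C1(OCc1ccccc1)C1(N3CCCC3)[C@@H](C)CC[C@H](C(C)C)C21 | intermediate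
26 | 4a-(pyrrolidin-1-yl)-4a,8a-dihydro precursor of 27 (C5=C6 and C7=C8 double bonds; C1 R, C4 S) | O=CC1=C(c2c(OCc3ccccc3)cc(/C=C/c3ccc(OCc4ccccc4)cc3)oc2=O)C2[C@@H](C(C)C)CC[C@H](C)C2(N2CCCC2)C(OCc2ccccc2)=C1OCc1ccccc1 | intermediate
27 | tetra-O-benzyl heimiomycin A, (1R,4S) | CC(C)[C@H]1CC[C@H](C)c2c(OCc3ccccc3)c(OCc3ccccc3)c(C=O)c(-c3c(OCc4ccccc4)cc(/C=C/c4ccc(OCc5ccccc5)cc4)oc3=O)c21 | intermediate
28 | heimiomycin A, (1R,4S) | CC(C)[C@H]1CC[C@H](C)c2c(O)c(O)c(C=O)c(-c3c(O)cc(/C=C/c4ccc(O)cc4)oc3=O)c21 | target

Total step count: 14. Longest linear sequence: 9 steps (1, 2, 3, 4, 7, 8, 9, 13, 14).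

Steps most likely to fail

Step 13. Bond formation between the secondary enamine carbon next to the isopropyl-bearing C1 and the fully substituted C6 may be too slow. Four processes could then take over:
- reversible addition at the formyl group
- displacement of the C4 benzyloxy group
- opening of the pyranone by released pyrrolidine
- proton-mediated equilibration of the enamine, which would erode C4

The fallback sets out from lithium enolate 22 and diene 18 and returns at 27. Enolate 22 is silylated with Me3SiCl to the kinetic trimethylsilyl enol ether F1, which cannot tautomerise and releases no amine. Under Sc(OTf)3 catalysis (coordination at the formyl oxygen), a Mukaiyama–Michael addition of F1 to C6, with closure of C3 onto the oxocarbenium carbon, gives the silyloxy bridged lactone F2. This is the Lewis-acid-promoted cycloaddition known for acceptor-substituted 2-pyranones and silyl enol ethers. Heating expels CO2 to the silyloxycyclohexadiene F3, and catalytic TsOH removes trimethylsilanol to give 27.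

Step 7. The alkoxy-substituted malonyl dichloride may self-condense or fragment through its ketene faster than it acylates the hindered methylene of 11. The fallback sets out from 11 and returns at 16, and it installs the C3 oxygen after ring closure. Compound 11 is condensed with the stable parent malonyl dichloride to the 3-unsubstituted hydroxypyranone thioester F4. Regitz diazo transfer (4-acetamidobenzenesulfonyl azide, Et3N) then gives the 3-diazopyran-2,4-dione F5. Rh2(OAc)4-catalysed O–H insertion into benzyl alcohol, followed by enolisation, delivers 16.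

Step 9. Insertion of palladium into the C–S bond, which is flanked by a benzyloxy group and ring C, may be sluggish. Silane-mediated saturation of the styryl double bond or decarbonylation could then compete. The fallback sets out from 17 and returns at 18 without palladium hydride chemistry. Thiophilic hydrolysis with AgO2CCF3 in aqueous THF gives the pyranone-5-carboxylic acid F6. Oxalyl chloride with catalytic DMF gives the acid chloride F7. One equivalent of LiAlH(OtBu)3 in THF at −78 °C, the classical acid chloride to aldehyde reduction, then gives 18.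

Further compounds
F1 | step 13 | trimethyl{[(3R,6S)-6-methyl-3-(propan-2-yl)cyclohex-1-en-1-yl]oxy}silane | CC(C)[C@H]1CC[C@H](C)C(O[Si](C)(C)C)=C1
F2 | step 13 | silyloxy bridged lactone (analogue of 25 with OSiMe3 on C4a) | O=C1OC2(c3c(OCc4ccccc4)cc(/C=C/c4ccc(OCc5ccccc5)cc4)oc3=O)C(C=O)=C(OCc3ccccc3)C1(OCc1ccccc1)C1(O[Si](C)(C)C)[C@@H](C)CC[C@H](C(C)C)C21
F3 | step 13 | silyloxycyclohexadiene (analogue of 26 with OSiMe3 on C4a) | O=CC1=C(c2c(OCc3ccccc3)cc(/C=C/c3ccc(OCc4ccccc4)cc3)oc2=O)C2[C@@H](C(C)C)CC[C@H](C)C2(O[Si](C)(C)C)C(OCc2ccccc2)=C1OCc1ccccc1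
F4 | step 7 | S-ethyl 4-hydroxy-2-oxo-6-(ring C unit)-2H-pyran-5-carbothioate | CCSC(=O)c1c(O)cc(=O)oc1-c1c(OCc2ccccc2)cc(/C=C/c2ccc(OCc3ccccc3)cc2)oc1=O
F5 | step 7 | S-ethyl 3-diazo-2,4-dioxo-6-(ring C unit)-3,4-dihydro-2H-pyran-5-carbothioate | CCSC(=O)C1=C(c2c(OCc3ccccc3)cc(/C=C/c3ccc(OCc4ccccc4)cc3)oc2=O)OC(=O)C(=[N+]=[N-])C1=O
F6 | step 9 | 3,4-bis(benzyloxy)-2-oxo-6-(ring C unit)-2H-pyran-5-carboxylic acid | OC(=O)c1c(OCc2ccccc2)c(OCc2ccccc2)c(=O)oc1-c1c(OCc2ccccc2)cc(/C=C/c2ccc(OCc3ccccc3)cc2)oc1=O
F7 | step 9 | 3,4-bis(benzyloxy)-2-oxo-6-(ring C unit)-2H-pyran-5-carbonyl chloride | ClC(=O)c1c(OCc2ccccc2)c(OCc2ccccc2)c(=O)oc1-c1c(OCc2ccccc2)cc(/C=C/c2ccc(OCc3ccccc3)cc2)oc1=O
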